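Numbering: heptenyl chain C1–C7 from the styryl carbon; ring A is the trioxygenated ring, acyl at C1'. The route rests on disconnecting C3–C4, between the ring-A-bearing stereocentre and its CH2 neighbour. The key step exploits that the phenolic oxygen at C4', ring carbon C3', C3 and the C1=C2 styryl unit with its 4-oxyphenyl ring are together the ring-opened form of a 2-aryl-2H-chromene. A chiral phosphoric acid opens the racemic chromeno-chalcone to an achiral vinyl o-quinone methide, to which a raspberry-ketone-derived β-keto acid adds with loss of CO2. One operation joins the halves, sets C3, frees the phenol and creates the E-styrene; a ketoreductase then sets C5.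

Key step: step 5

Remark: the sense of induction of the phosphoric acid and the facial preference of the ketoreductase on this substrate cannot be predicted with certainty; the route assumes that the catalyst antipode and the enzyme (from a panel) that give 3R and 5S are chosen in a first run.

Step 1
Reactants: 1 (E)-3-(4-hydroxyphenyl)prop-2-enal
Product: 2 (E)-3-[4-(allyloxy)phenyl]prop-2-enal
Conditions: allyl bromide, K2CO3, DMF, rt
Reagents that add atoms: allyl bromide, C=CCBr
Why: Williamson ether synthesis on the phenoxide; the allyl ether is a donor that later assists heterolysis at C2 of the chromene and is removed at the end under neutral Pd(0) conditions.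

Step 2
Reactants: 2 (E)-3-[4-(allyloxy)phenyl]prop-2-enal; 3 1-(2,4-dihydroxy-6-methoxyphenyl)ethanone
Product: 5 1-[2-(4-allyloxyphenyl)-5-hydroxy-7-methoxy-2H-chromen-6-yl]ethanone (racemic), via vinyl o-quinone methide 4 (not isolated)
Conditions: EDDA (ethylenediammonium diacetate, 20 mol%), toluene, reflux
Reagents that add atoms: none
Why: Amine-salt-catalysed Knoevenagel-type condensation at C3' (flanked by both hydroxyls and the most enol-like carbon of the monochelated resorcinol) gives 4, whose oxa-6π electrocyclisation through the non-chelated 4'-oxygen closes the 2H-pyran ring (formal [3+3] chromene annulation); C2 is formed racemic, which is of no consequence.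

Step 3
Reactants: 5 1-[2-(4-allyloxyphenyl)-5-hydroxy-7-methoxy-2H-chromen-6-yl]ethanone; 6 4-(allyloxy)benzaldehyde
Product: 8 (E)-1-[2-(4-allyloxyphenyl)-5-hydroxy-7-methoxy-2H-chromen-6-yl]-3-(4-allyloxyphenyl)prop-2-en-1-one (racemic), via aldol adduct 7 (not isolated)
Conditions: KOH, EtOH/H2O, rt; then AcOH to pH 6
Reagents that add atoms: none
Why: Claisen–Schmidt condensation: the acetyl enolate adds to the non-enolisable aldehyde and aldol 7 dehydrates (E1cB) to the E-enone, the 4'-oxygen being tied up in the pyran ring so that the ketone is not deactivated as a para-phenoxide.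

Step 4
Reactants: 9 4-(4-hydroxyphenyl)butan-2-one (raspberry ketone)
Product: 11 5-(4-hydroxyphenyl)-3-oxopentanoic acid, via dilithium enolate 10 (not isolated)
Conditions: LDA (2.2 equiv), THF, −78 °C; CO2; 1 M HCl, 0 °C
Reagents that add atoms: carbon dioxide, O=C=O
Why: After the phenol, LDA removes a methyl proton under kinetic control and the less substituted lithium enolate 10 is C-carboxylated by CO2 (enolate carboxylation), which gives a regiodefined methyl-ketone enolate equivalent that is used at once because it decarboxylates on standing.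

Step 5
Reactants: 8 (E)-1-[2-(4-allyloxyphenyl)-5-hydroxy-7-methoxy-2H-chromen-6-yl]-3-(4-allyloxyphenyl)prop-2-en-1-one; 11 5-(4-hydroxyphenyl)-3-oxopentanoic acid
Product: 14 (E)-1-[3-[(1E,3R)-1-(4-allyloxyphenyl)-7-(4-hydroxyphenyl)-5-oxohept-1-en-3-yl]-2,4-dihydroxy-6-methoxyphenyl]-3-(4-allyloxyphenyl)prop-2-en-1-one, via ring-opened o-quinone methide 12 (not isolated), via alkylated β-keto acid 13 (not isolated)
Conditions: TRIP (10 mol%, as the single enantiomer that gives 3R), toluene, 0 °C → rt, then 40 °C
Reagents that add atoms: none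
Why: Proposed new method: the phosphoric acid protonates O1 of 8, heterolysis of the O1–C2 bond (benzylic to the 4-allyloxyphenyl ring, allylic, acylphenol as leaving group) gives the phosphate-bound vinyl o-quinone methide 12, the enol of 11 held by the same phosphate adds to its methide carbon, and 13 loses CO2; the closest known reaction type is the phosphoric-acid-catalysed conjugate addition of enols, including decarboxylative addition of β-keto acids, to o-quinone methides generated in situ from o-hydroxybenzyl alcohols. No ring is closed; the pyran ring is opened, and reversible opening and closure channels both enantiomers of 8 through the same achiral intermediate. The new stereocentre C3 is controlled by the chiral phosphate, which blocks one face of the planar methide carbon in a hydrogen-bonded, [4+2]-like transition state. The step needs 1,4- and not 1,6-addition: the phosphate bridge between the ring-A oxygen and the enol reaches only the proximal carbon, and only the 1,4-adduct keeps the alkene conjugated with the unhindered aryl ring. It also needs C–O ionisation to outrun C3-protonation of the chromene, which the donor aryl group at C2 and the weak acid are meant to secure; the E-alkene follows from the extended geometry of 12. The chalcone enone is a much weaker acceptor and should remain untouched.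

Step 6
Reactants: 14 (E)-1-[3-[(1E,3R)-1-(4-allyloxyphenyl)-7-(4-hydroxyphenyl)-5-oxohept-1-en-3-yl]-2,4-dihydroxy-6-methoxyphenyl]-3-(4-allyloxyphenyl)prop-2-en-1-one
Product: 15 (E)-1-[3-[(1E,3R,5S)-1-(4-allyloxyphenyl)-5-hydroxy-7-(4-hydroxyphenyl)hept-1-en-3-yl]-2,4-dihydroxy-6-methoxyphenyl]-3-(4-allyloxyphenyl)prop-2-en-1-one
Conditions: ketoreductase (KRED), NADP+ (cat.), i-PrOH, phosphate buffer pH 7, DMSO (10%), 30 °C
Reagents that add atoms: none
Why: Enzymatic carbonyl reduction (ketoreductase, NADPH-dependent alcohol dehydrogenase class): hydride is delivered to one face of the open-chain dialkyl ketone (drained from its hemiketal equilibrium) under control of the active site and not of C3, giving the 5S alcohol, while the conjugated, hydrogen-bonded aryl enone and the alkenes are not substrates.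

Step 7
Reactants: 15 (E)-1-[3-[(1E,3R,5S)-1-(4-allyloxyphenyl)-5-hydroxy-7-(4-hydroxyphenyl)hept-1-en-3-yl]-2,4-dihydroxy-6-methoxyphenyl]-3-(4-allyloxyphenyl)prop-2-en-1-one
Product: 16 calyxin A
Conditions: Pd(PPh3)4 (5 mol%), N-methylaniline, THF, rt
Reagents that add atoms: none
Why: Tsuji–Trost deallylation: Pd(0) ionises both aryl allyl ethers to π-allyl complexes that are trapped by the amine, under neutral conditions that leave the chalcone, the styrene, the secondary alcohol and both stereocentres untouched.

Compound list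
1 | (E)-3-(4-hydroxyphenyl)prop-2-enal (4-hydroxycinnamaldehyde) | O=C/C=C/c1ccc(O)cc1 | starting material
2 | (E)-3-[4-(allyloxy)phenyl]prop-2-enal | O=C/C=C/c1ccc(OCC=C)cc1 | intermediate
3 | 1-(2,4-dihydroxy-6-methoxyphenyl)ethanone | CC(=O)c1c(O)cc(O)cc1OC | starting material
4 | vinyl o-quinone methide, 4-acetyl-3-hydroxy-5-methoxy-2-[(E)-3-(4-allyloxyphenyl)prop-2-enylidene]cyclohexa-3,5-dien-1-one (ring-alkylidene geometry not fixed) | CC(=O)C1=C(O)C(=C/C=C/c2ccc(OCC=C)cc2)C(=O)C=C1OC | intermediate
5 | 1-[2-(4-allyloxyphenyl)-5-hydroxy-7-methoxy-2H-chromen-6-yl]ethanone (racemic at C2) | CC(=O)c1c(OC)cc2OC(c3ccc(OCC=C)cc3)C=Cc2c1O | intermediate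
6 | 4-(allyloxy)benzaldehyde | O=Cc1ccc(OCC=C)cc1 | starting material
7 | aldol adduct, 1-[2-(4-allyloxyphenyl)-5-hydroxy-7-methoxy-2H-chromen-6-yl]-3-(4-allyloxyphenyl)-3-hydroxypropan-1-one (diastereomer mixture) | O=C(CC(O)c1ccc(OCC=C)cc1)c1c(OC)cc2OC(c3ccc(OCC=C)cc3)C=Cc2c1O | intermediate
8 | (E)-1-[2-(4-allyloxyphenyl)-5-hydroxy-7-methoxy-2H-chromen-6-yl]-3-(4-allyloxyphenyl)prop-2-en-1-one (racemic at C2) | O=C(/C=C/c1ccc(OCC=C)cc1)c1c(OC)cc2OC(c3ccc(OCC=C)cc3)C=Cc2c1O | intermediate
9 | 4-(4-hydroxyphenyl)butan-2-one (raspberry ketone) | CC(=O)CCc1ccc(O)cc1 | starting material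
10 | dilithium 4-(3-oxidobut-3-enyl)phenolate (dilithium enolate of 9) | [Li+].[Li+].C=C([O-])CCc1ccc([O-])cc1 | intermediate
11 | 5-(4-hydroxyphenyl)-3-oxopentanoic acid | OC(=O)CC(=O)CCc1ccc(O)cc1 | intermediate
12 | ring-opened o-quinone methide, 2-[(E)-3-(4-allyloxyphenyl)prop-2-enylidene]-4-[(E)-3-(4-allyloxyphenyl)prop-2-enoyl]-3-hydroxy-5-methoxycyclohexa-3,5-dien-1-one (achiral; ring-alkylidene geometry not fixed) | O=C(/C=C/c1ccc(OCC=C)cc1)C1=C(O)C(=C/C=C/c2ccc(OCC=C)cc2)C(=O)C=C1OC | intermediate
13 | alkylated β-keto acid, 2-[(E)-1-[3-[(E)-3-(4-allyloxyphenyl)prop-2-enoyl]-2,6-dihydroxy-4-methoxyphenyl]-3-(4-allyloxyphenyl)allyl]-5-(4-hydroxyphenyl)-3-oxopentanoic acid (aryl-bearing carbon configured as in 14, both epimers at C2 of the acid) | COc1cc(O)c([C@@H](/C=C/c2ccc(OCC=C)cc2)C(C(=O)O)C(=O)CCc2ccc(O)cc2)c(O)c1C(=O)/C=C/c1ccc(OCC=C)cc1 | intermediate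
14 | (E)-1-[3-[(1E,3R)-1-(4-allyloxyphenyl)-7-(4-hydroxyphenyl)-5-oxohept-1-en-3-yl]-2,4-dihydroxy-6-methoxyphenyl]-3-(4-allyloxyphenyl)prop-2-en-1-one | COc1cc(O)c([C@@H](/C=C/c2ccc(OCC=C)cc2)CC(=O)CCc2ccc(O)cc2)c(O)c1C(=O)/C=C/c1ccc(OCC=C)cc1 | intermediate
15 | (E)-1-[3-[(1E,3R,5S)-1-(4-allyloxyphenyl)-5-hydroxy-7-(4-hydroxyphenyl)hept-1-en-3-yl]-2,4-dihydroxy-6-methoxyphenyl]-3-(4-allyloxyphenyl)prop-2-en-1-one | COc1cc(O)c([C@@H](/C=C/c2ccc(OCC=C)cc2)C[C@@H](O)CCc2ccc(O)cc2)c(O)c1C(=O)/C=C/c1ccc(OCC=C)cc1 | intermediate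
16 | calyxin A, (E)-1-[2,4-dihydroxy-3-[(1E,3R,5S)-5-hydroxy-1,7-bis(4-hydroxyphenyl)hept-1-en-3-yl]-6-methoxyphenyl]-3-(4-hydroxyphenyl)prop-2-en-1-one | COc1cc(O)c([C@@H](/C=C/c2ccc(O)cc2)C[C@@H](O)CCc2ccc(O)cc2)c(O)c1C(=O)/C=C/c1ccc(O)cc1 | target

Total step count: 7. Longest linear sequence: 6 steps (steps 1, 2, 3, 5, 6, 7).

Steps most likely to fail

Step 5 (proposed new method). The acid may protonate C3 of the chromene faster than it ionises the O1–C2 bond, so that the nucleophile adds with the pyran ring still closed. The nucleophile may also add at the distal allylic carbon, or the facial selectivity may be poor. The fallback uses known chemistry, sets out from 8 and 9 and comes back at 15. Ketone 9 is bis-silylated through dianion 10 (LDA, then TBSCl) to the silyl enol ether tert-butyl-[4-[3-(tert-butyldimethylsilyloxy)but-3-enyl]phenoxy]dimethylsilane F1. Heating 8 with F1 in toluene at 110 °C opens the chromene by thermal retro-6π electrocyclisation to 12, which is trapped in an inverse-electron-demand hetero-Diels–Alder reaction as the racemic 2-silyloxychroman cycloadduct F2. HF·pyridine cleaves the silyl ketal and the aryl silyl ether to the racemic ketone F3. The ketoreductase of step 6 then reduces both enantiomers to 5S alcohols, 15 and its (3S,5S) diastereomer F4. These are separated by chromatography and 15 re-enters the route.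

Step 6. The enzyme may not accept a ketone with two large substituents, or may reduce it with poor facial selectivity. The fallback sets out from 14 and comes back at 15. NaBH4 in THF/MeOH at −40 °C should reduce only the dialkyl ketone, without stereocontrol, to 15 and its (3R,5R) epimer F5. The two diastereomers are separated by preparative HPLC.

Step 2. The condensation may take place at C5' (between the 4'-hydroxyl and the methoxy group) instead of C3', giving the wrong regiochemistry. The fallback sets out from 2 and comes back at 5. Aldehyde 2 is condensed under the same EDDA conditions with commercial 1-(2,4,6-trihydroxyphenyl)ethanone, whose two free ring positions are equivalent. This gives 1-[2-(4-allyloxyphenyl)-5,7-dihydroxy-2H-chromen-6-yl]ethanone F6, which is freed from any isomer closed through a 2'-oxygen by chromatography. Selective methylation of the less hindered 7-hydroxyl (Me2SO4, K2CO3, acetone; the 5-hydroxyl stays chelated) gives 5.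

Further compounds
F1 | step 5 | tert-butyl-[4-[3-(tert-butyldimethylsilyloxy)but-3-enyl]phenoxy]dimethylsilane | C=C(O[Si](C)(C)C(C)(C)C)CCc1ccc(O[Si](C)(C)C(C)(C)C)cc1
F2 | step 5 | (E)-3-(4-allyloxyphenyl)-1-[4-[(E)-2-(4-allyloxyphenyl)vinyl]-2-(tert-butyldimethylsilyloxy)-2-[2-[4-(tert-butyldimethylsilyloxy)phenyl]ethyl]-5-hydroxy-7-methoxychroman-6-yl]prop-2-en-1-one (racemic, diastereomer mixture) | COc1cc2OC(CCc3ccc(O[Si](C)(C)C(C)(C)C)cc3)(O[Si](C)(C)C(C)(C)C)CC(/C=C/c3ccc(OCC=C)cc3)c2c(O)c1C(=O)/C=C/c1ccc(OCC=C)cc1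
F3 | step 5 | racemic form of 14, (E)-1-[3-[(1E)-1-(4-allyloxyphenyl)-7-(4-hydroxyphenyl)-5-oxohept-1-en-3-yl]-2,4-dihydroxy-6-methoxyphenyl]-3-(4-allyloxyphenyl)prop-2-en-1-one | COc1cc(O)c(C(/C=C/c2ccc(OCC=C)cc2)CC(=O)CCc2ccc(O)cc2)c(O)c1C(=O)/C=C/c1ccc(OCC=C)cc1
F4 | step 5 | (3S,5S) diastereomer of 15 | COc1cc(O)c([C@H](/C=C/c2ccc(OCC=C)cc2)C[C@@H](O)CCc2ccc(O)cc2)c(O)c1C(=O)/C=C/c1ccc(OCC=C)cc1
F5 | step 6 | (3R,5R) epimer of 15 | COc1cc(O)c([C@@H](/C=C/c2ccc(OCC=C)cc2)C[C@H](O)CCc2ccc(O)cc2)c(O)c1C(=O)/C=C/c1ccc(OCC=C)cc1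
F6 | step 2 | 1-[2-(4-allyloxyphenyl)-5,7-dihydroxy-2H-chromen-6-yl]ethanone (racemic) | CC(=O)c1c(O)cc2OC(c3ccc(OCC=C)cc3)C=Cc2c1O
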